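**Design of a total synthesis of bisoflavolin N (15) by twofold Claisen folding of a bis(triketo ester)**

## The problem

Bisoflavolin N (15) is a dimer of genistein in which two 5,7-dihydroxy-3-aryl-4H-chromen-4-one units are joined by one C3'–C3''' bond between the two rings B, ortho to each 4'-hydroxyl, and one ring A carries chlorine at C8. There is no stereocentre, and the biaryl axis has only two ortho substituents and rotates freely, so the tasks are connectivity, regiochemistry and the single element that breaks the twofold symmetry. Only the C8–Cl bond distinguishes the halves, so they must be differentiated either early (two building blocks) or late (mono-functionalisation of a symmetric dimer), and chlorine must go to C8, not C6. The six phenols make every ring electron-rich and open to oxidation and over-halogenation. The pyranone C2 is a vinylogous ester carbon that hydroxide or alkoxide opens, so strongly basic C–C bond formation must precede closure of ring C, and the aryl chloride forbids careless hydrogenolysis. The enabling feature is ring A: C5, C7 and C8a bear oxygen and C4a bears the C4 carbonyl, which is the pattern of an acylphloroglucinol and therefore of a 3,5,7-triketo ester folded by attack of C6 on C1, with the C3–C4 unit as the arylacetyl starter hanging from the ring B biphenyl. A phloroglucinol made this way is symmetric about its acyl axis, so ring C closes unambiguously onto either ortho hydroxyl, but chlorine cannot be carried through the fold and must come afterwards.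

## Retrosynthesis

**15 ⇒ 14.** The six O–CH3 bonds are cut last. Methyl ethers are chosen because the two ring B oxygens must pass through palladium, amide-base and alkoxide chemistry, and the ring A oxygens need alkylation only for the chlorination. One Lewis-acid operation then frees all six. The forward step must cleave chelated and non-chelated ethers without touching C8–Cl or the pyranones.

**14 ⇒ 13.** The C8–Cl bond is cut next. Chlorine is late because the fold gives a symmetric ring A. In a 5,7-dimethoxychromone, C8 is the expected site: it is para to the 5-methoxy group, ortho to the 7-methoxy group and O1, and less hindered than C6 between two methoxy groups. A free chelated 5-hydroxyl would shift attack toward C6, which is why 13 is fully methylated. Compound 13 is C2-symmetric, so everything before it runs identically on both halves. The price is a statistical mono-chlorination, taken to partial conversion with recycling of 13.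

**13 ⇒ 12 ⇒ 11.** Four O–CH3 bonds are removed to give tetraol 12. Then O1–C2 and C2–C3 of each chromone are cut, which takes out C2 as a one-carbon electrophile and leaves the bis(2,4,6-trihydroxydeoxybenzoin) 11. The neighbouring cut at C3–C1' (coupling of 3-halochromones with a biphenyl) would need rings A and C made separately and would discard the arylacetyl logic. The forward reaction must formylate both benzylic methylenes and cyclise in the presence of free phenols. The two ortho hydroxyls of each ring are equivalent, so one product results.

**11 ⇒ 10 (key disconnection).** The C4a–C5 bond of each future chromone is cut, which is C6–C1 of each chain. Both rings A open into linear methyl 3,5,7-trioxooctanoate chains whose C8 is the benzylic carbon of ring B. The neighbouring cut at C4–C4a (Friedel–Crafts acylation of a bought trioxygenated benzene) is shorter and is kept in reserve. The Claisen fold is preferred as the design because it assembles both rings A from acetate units on the biphenyl in one operation and leaves no pre-formed ring A to protect. Compound 10 is acyclic apart from the biphenyl. The forward reaction must fold by Claisen, not aldol, and must do so on both chains.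

**10 ⇒ 8 (through 9).** The two methyl ester C1–O bonds are cut. The free triketo ester is too ready to fold to be carried through a C–C bond formation, so C1 and C3 of each chain are masked as a 2,2-dimethyl-1,3-dioxin-4-one in 8. Heating releases the acylketene 9 under neutral conditions, and methanol traps it as the ester.

**8 ⇒ 5 + 7.** The C6–C7 bond of each chain is cut. The electrophile is bis(N-methoxy-N-methylamide) 5 and the nucleophile is the dianion of acetonyl dioxinone 7, which reacts at its terminal carbon. Cutting C4–C5 instead would require an activated β-keto acid of the biphenyl, which is unstable. The forward reaction asks for C-acylation in competition with enolisation of the arylacetyl amide.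

**7 ⇒ 6; 5 ⇒ 4.** Compound 7 is the γ-acetylation product of commercial dioxinone 6. Amide 5 comes from diester 4 by direct aminolysis.

**4 ⇒ 2 + 3; 3 ⇒ 2 ⇒ 1.** The biaryl C–C bond of 4 is cut into bromo ester 2 and pinacol boronate 3. Boronate 3 is the borylation product of 2, and 2 is the methyl ester of commercial acid 1, so one aromatic building block supplies both rings B and both C3–C4 units. A reductive homocoupling of 2 with a stoichiometric metal reductant would be one step shorter, but it risks loss of bromide by reduction next to the methoxy group. The palladium-catalysed cross-coupling is taken as the more dependable way to the same symmetric biaryl, and stray homocoupling of either partner leads to 4 as well. The forward reactions must leave the methyl esters untouched.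

## Roads not taken

**Alternative 1:** Both C3–C1' bonds are traced back to C2–C1' bonds, giving the bis-flavanone A2. In the forward key step a trivalent iodine or trivalent thallium oxidant induces a 2,3-aryl shift in each flavanone and delivers A1, which is identical with 14.
- Merits: ring A is bought as an acetophenone, the flavanones arise from aldol condensation and oxa-Michael closure on the ring B biphenyl, and each migrating ring B carries a para-methoxy group, which favours the shift. The sequence is clearly shorter than the chosen one.
- Weak points: flavanone oxidation competes with dehydrogenation to flavones, and a single failure at either site gives an isomer of A1 that is hard to remove. Thallium is toxic. An unsymmetrical A2 needs two different acetophenones on one symmetric biphenyl (again statistical), unless chlorine is introduced late exactly as here.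
- Comparison: in step economy this road is better. The chosen plan sets against it an isoflavone construction with no flavone/isoflavone ambiguity, because C2 is added to a deoxybenzoin, and a ring A synthesis that needs no differentiated phloroglucinol building block.

**Alternative 2:** Two C–C bonds of one ring B (C1'–C6' and C2'–C3') are cut, and that ring is built by an enamine-driven Robinson annulation of a four-carbon aldehyde ester onto an aryl vinyl ketone. The product is racemic cyclohexenone A3, which is aromatised later.
- Merits: the two rings B differ from the outset. One is a bromoanisole and the other carries the acetic ester arm and a masked phenol, so the chlorinated half could be built on a defined side. This solves the desymmetrisation that the chosen plan leaves to a statistical step, and in this respect it is better.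
- Weak points: the key step builds a benzene ring that can be bought, creates a stereocentre only to destroy it, and needs an extra aromatisation. The bromide must still become a second arylacetyl unit. The sequence is long and linear.
- Comparison: the chosen plan answers the symmetry problem less elegantly but with far fewer operations, each run on both halves at once, and with recovery of unreacted 13.

**Alternative 3:** Both C3–C4 bonds are traced back through a 1,2-acyl shift to the bis(chalcone epoxide) A5. A boron Lewis acid opens each trans-epoxide at the benzylic carbon, the aroyl group migrates, and the bis(α-formyl deoxybenzoin) A4 results as its enol. Debenzylation and cyclodehydration then close ring C.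
- Merits: C2 arrives with the chalcone and no formylation is needed. Chlorine is carried from the start, and the benzyl-protected oxygen next to C–Cl becomes O1, so the C8 position is fixed by construction. That is better than the late electrophilic chlorination chosen here.
- Weak points: A5 is unsymmetrical and needs two different acetophenones on one biphenyl (statistical or stepwise). The chlorinated, differentially protected acetophenone needs its own regiocontrolled synthesis. Acyl migration must beat hydride shift at two sites, and benzyl removal beside an aryl chloride cannot rely on plain hydrogenolysis.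
- Comparison: chlorine regiochemistry is better here and the length is comparable. The chosen plan offers a fully symmetric sequence from one cheap aromatic building block up to 13 and a ring A construction with no protecting-group pattern to design.

Key step: step 8

Assumption: the 2,2'-dioxygenated biphenyl axis is taken as freely rotating, so every compound is treated as one achiral species; equivalents in twofold reactions refer to the whole molecule.

## Route

Step 1
Reactants: 1 2-(3-bromo-4-methoxyphenyl)acetic acid
Product: 2 methyl 2-(3-bromo-4-methoxyphenyl)acetate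
Conditions: MeOH, H2SO4 (cat.), reflux
Reagents that add atoms: methanol, CO
Why: Fischer esterification of an unhindered arylacetic acid; the ester protects the acid during the palladium steps and is the handle for amide formation.

Step 2
Reactants: 2 methyl 2-(3-bromo-4-methoxyphenyl)acetate
Product: 3 methyl 2-[4-methoxy-3-(4,4,5,5-tetramethyl-1,3,2-dioxaborolan-2-yl)phenyl]acetate
Conditions: B2pin2 (1.1 equiv), PdCl2(dppf) (3 mol %), KOAc (3 equiv), 1,4-dioxane, 90 °C
Reagents that add atoms: bis(pinacolato)diboron, CC1(C)OB(OC1(C)C)B1OC(C)(C)C(C)(C)O1
Why: Miyaura borylation, run on one half of the batch of 2: zerovalent palladium inserts into C–Br, acetate-assisted transmetalation with B2pin2 and reductive elimination give the aryl pinacol boronate. The weak base KOAc leaves the methyl ester and its α-protons alone and holds back premature coupling of 3 with unreacted 2.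

Step 3
Reactants: 2 methyl 2-(3-bromo-4-methoxyphenyl)acetate; 3 methyl 2-[4-methoxy-3-(4,4,5,5-tetramethyl-1,3,2-dioxaborolan-2-yl)phenyl]acetate
Product: 4 dimethyl 2,2'-(6,6'-dimethoxybiphenyl-3,3'-diyl)diacetate
Conditions: Pd(PPh3)4 (5 mol %), K3PO4, 1,4-dioxane–H2O (10:1), 85 °C
Reagents that add atoms: none
Why: Suzuki–Miyaura cross-coupling of an aryl bromide with an aryl pinacol boronate, each carrying a single ortho-methoxy group, a degree of hindrance that Pd(PPh3)4 handles routinely. Both partners derive from 2, so only the symmetric biaryl can form and homocoupling of either partner leads to the same product; phosphate with little water keeps the methyl esters intact.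

Step 4
Reactants: 4 dimethyl 2,2'-(6,6'-dimethoxybiphenyl-3,3'-diyl)diacetate
Product: 5 2,2'-(6,6'-dimethoxybiphenyl-3,3'-diyl)bis(N-methoxy-N-methylacetamide)
Conditions: MeNH(OMe)·HCl, iPrMgCl, THF, −20 → 0 °C
Reagents that add atoms: N,O-dimethylhydroxylamine hydrochloride, CNOC.Cl
Why: Direct ester-to-Weinreb-amide conversion by the magnesium amide of N,O-dimethylhydroxylamine; at low temperature aminolysis is faster than enolisation of the arylacetate.

Step 5
Reactants: 6 2,2,6-trimethyl-4H-1,3-dioxin-4-one
Product: 7 2,2-dimethyl-6-(2-oxopropyl)-4H-1,3-dioxin-4-one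
Conditions: LiN(SiMe3)2, THF, −78 °C; then AcCl (0.5 equiv), −78 → −20 °C
Reagents that add atoms: acetyl chloride, CC(Cl)=O
Why: Vinylogous (γ) C-acylation of the lithium dienolate of the dioxinone; half an equivalent of acid chloride is used because the more acidic product consumes a second dienolate.

Step 6
Reactants: 5 2,2'-(6,6'-dimethoxybiphenyl-3,3'-diyl)bis(N-methoxy-N-methylacetamide); 7 2,2-dimethyl-6-(2-oxopropyl)-4H-1,3-dioxin-4-one
Product: 8 6,6'-[(6,6'-dimethoxybiphenyl-3,3'-diyl)bis(2,4-dioxopentane-5,1-diyl)]bis(2,2-dimethyl-4H-1,3-dioxin-4-one)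
Conditions: 7 (3 equiv), LiN(iPr)2 (LDA, 6.2 equiv), THF, −78 °C; then 5, −78 → −30 °C; aq. NH4Cl
Reagents that add atoms: none
Why: Claisen-type C-acylation of a 1,3-dicarbonyl dianion at its terminal (most basic) carbon by a Weinreb amide. The chelated tetrahedral adduct survives until the quench, so no over-addition occurs and the acidic product does not consume dianion; excess dianion compensates for any enolisation of the amide.

Step 7
Reactants: 8 6,6'-[(6,6'-dimethoxybiphenyl-3,3'-diyl)bis(2,4-dioxopentane-5,1-diyl)]bis(2,2-dimethyl-4H-1,3-dioxin-4-one)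
Product: 10 dimethyl 8,8'-(6,6'-dimethoxybiphenyl-3,3'-diyl)bis(3,5,7-trioxooctanoate), via bis(acylketene) 9 (not isolated)
Conditions: MeOH (excess), PhMe, 110 °C, sealed tube; crude product used directly
Reagents that add atoms: methanol, CO
Why: Thermal retro-hetero-Diels–Alder fragmentation of each dioxinone expels acetone and gives an acylketene, which excess methanol traps as the β-keto ester faster than the internal enol can close a pyranone. No base is present, so the chain stays unfolded.

Step 8
Reactants: 10 dimethyl 8,8'-(6,6'-dimethoxybiphenyl-3,3'-diyl)bis(3,5,7-trioxooctanoate)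
Product: 11 2,2'-(6,6'-dimethoxybiphenyl-3,3'-diyl)bis[1-(2,4,6-trihydroxyphenyl)ethan-1-one]
Conditions: Mg(OMe)2 (excess), MeOH, 25 → 65 °C, Ar; then 1 M HCl
Reagents that add atoms: none
Why: Mg(OMe)2 deprotonates C4 and C6 and holds the 3,5,7-tricarbonyl array of each chain as a magnesium-chelated bis-enolate, so that no ketone carbonyl remains electrophilic and the methyl ester carbon C1 is the only acyl acceptor. The C6 enolate carbon adds to C1, methoxide leaves and the 2-acylcyclohexane-1,3,5-trione tautomerises to the aromatic triol; this is the known Claisen (Dieckmann-type) cyclisation of 3,5,7-triketo esters to acylphloroglucinols, run here on two chains of one molecule. Each ring A closes as a six-membered carbocycle by 6-exo-trig attack of an enolate carbon on the ester carbonyl, the new bond being C6–C1 of the chain (C4a–C5 of the chromone). No stereocentre is formed. The selectivity needed is Claisen folding over aldol folding (C2 onto C7, which would give a 6-benzylresorcylate) and over O-acylation to a 4-hydroxy-2-pyranone; magnesium chelation of the ketones, exclusion of water and the match of methoxide with the methyl ester secure the first, and a pyranone, if formed, is reopened by methoxide to the same chain. Enolisation of C7 toward the benzylic C8 lowers the electrophilicity of C7 further, which also disfavours the aldol mode. The two chains are separated by the biphenyl and should fold independently, so the twofold reaction needs only full conversion of both.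

Step 9
Reactants: 11 2,2'-(6,6'-dimethoxybiphenyl-3,3'-diyl)bis[1-(2,4,6-trihydroxyphenyl)ethan-1-one]
Product: 12 3,3'-(6,6'-dimethoxybiphenyl-3,3'-diyl)bis(5,7-dihydroxy-4H-chromen-4-one)
Conditions: BF3·OEt2, DMF, 25 °C; then MsCl, DMF, 70 °C
Reagents that add atoms: N,N-dimethylformamide, CN(C)C=O
Why: Vilsmeier-type formylation of the benzylic methylene of a boron-chelated 2-hydroxydeoxybenzoin by the DMF–MsCl iminium salt, followed by cyclisation with loss of dimethylamine; this is the standard isoflavone ring closure. It tolerates free phenols, and the two ortho hydroxyls of each ring are equivalent, so only one chromone can form.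

Step 10
Reactants: 12 3,3'-(6,6'-dimethoxybiphenyl-3,3'-diyl)bis(5,7-dihydroxy-4H-chromen-4-one)
Product: 13 3,3'-(6,6'-dimethoxybiphenyl-3,3'-diyl)bis(5,7-dimethoxy-4H-chromen-4-one)
Conditions: Me2SO4 (excess), K2CO3, acetone, reflux
Reagents that add atoms: dimethyl sulfate, COS(=O)(=O)OC
Why: Williamson O-methylation of phenols; prolonged reflux with excess reagent also alkylates the hydrogen-bonded 5-hydroxyls, which removes the chelate that would otherwise direct halogenation toward C6.

Step 11
Reactants: 13 3,3'-(6,6'-dimethoxybiphenyl-3,3'-diyl)bis(5,7-dimethoxy-4H-chromen-4-one)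
Product: 14 8-chloro-3-[3'-(5,7-dimethoxy-4-oxo-4H-chromen-3-yl)-6,6'-dimethoxybiphenyl-3-yl]-5,7-dimethoxy-4H-chromen-4-one
Conditions: N-chlorosuccinimide (0.9–1.0 equiv), DMF, 25 → 50 °C; recovered 13 recycled
Reagents that add atoms: N-chlorosuccinimide, O=C1CCC(=O)N1Cl
Why: Electrophilic aromatic chlorination of a 5,7-dimethoxychromone, which takes halogen at C8 (activated by the 5- and 7-methoxy groups and O1, less hindered than C6). Ring B, a mono-alkoxy arene, is much less reactive, and limiting the reagent holds the reaction at the mono-chloride with return of unreacted 13.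

Step 12
Reactants: 14 8-chloro-3-[3'-(5,7-dimethoxy-4-oxo-4H-chromen-3-yl)-6,6'-dimethoxybiphenyl-3-yl]-5,7-dimethoxy-4H-chromen-4-one
Product: 15 bisoflavolin N, 8-chloro-3-[3'-(5,7-dihydroxy-4-oxo-4H-chromen-3-yl)-6,6'-dihydroxybiphenyl-3-yl]-5,7-dihydroxy-4H-chromen-4-one
Conditions: BBr3 (excess), CH2Cl2, −78 → 40 °C; then MeOH, H2O
Reagents that add atoms: none
Why: Lewis-acid cleavage of aryl methyl ethers by BBr3 (O–B coordination, then bromide attack on methyl); the chelation-assisted 5-ethers and the electron-rich ring B ethers go first and the 7-ethers on warming, while the aryl chloride and the pyranone are inert.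

## Compound list

1 | 2-(3-bromo-4-methoxyphenyl)acetic acid | COc1ccc(CC(O)=O)cc1Br | starting material
2 | methyl 2-(3-bromo-4-methoxyphenyl)acetate | COC(=O)Cc1ccc(OC)c(Br)c1 | intermediate
3 | methyl 2-[4-methoxy-3-(4,4,5,5-tetramethyl-1,3,2-dioxaborolan-2-yl)phenyl]acetate | COC(=O)Cc1ccc(OC)c(B2OC(C)(C)C(C)(C)O2)c1 | intermediate
4 | dimethyl 2,2'-(6,6'-dimethoxybiphenyl-3,3'-diyl)diacetate | COC(=O)Cc1ccc(OC)c(-c2cc(CC(=O)OC)ccc2OC)c1 | intermediate
5 | 2,2'-(6,6'-dimethoxybiphenyl-3,3'-diyl)bis(N-methoxy-N-methylacetamide) | CON(C)C(=O)Cc1ccc(OC)c(-c2cc(CC(=O)N(C)OC)ccc2OC)c1 | intermediate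
6 | 2,2,6-trimethyl-4H-1,3-dioxin-4-one | CC1=CC(=O)OC(C)(C)O1 | starting material
7 | 2,2-dimethyl-6-(2-oxopropyl)-4H-1,3-dioxin-4-one | CC(=O)CC1=CC(=O)OC(C)(C)O1 | intermediate
8 | 6,6'-[(6,6'-dimethoxybiphenyl-3,3'-diyl)bis(2,4-dioxopentane-5,1-diyl)]bis(2,2-dimethyl-4H-1,3-dioxin-4-one) | COc1ccc(CC(=O)CC(=O)CC2=CC(=O)OC(C)(C)O2)cc1-c1cc(CC(=O)CC(=O)CC2=CC(=O)OC(C)(C)O2)ccc1OC | intermediate
9 | bis(acylketene), 8,8'-(6,6'-dimethoxybiphenyl-3,3'-diyl)bis(oct-1-ene-1,3,5,7-tetrone), not isolated | COc1ccc(CC(=O)CC(=O)CC(=O)C=C=O)cc1-c1cc(CC(=O)CC(=O)CC(=O)C=C=O)ccc1OC | intermediate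
10 | dimethyl 8,8'-(6,6'-dimethoxybiphenyl-3,3'-diyl)bis(3,5,7-trioxooctanoate) | COC(=O)CC(=O)CC(=O)CC(=O)Cc1ccc(OC)c(-c2cc(CC(=O)CC(=O)CC(=O)CC(=O)OC)ccc2OC)c1 | intermediate
11 | 2,2'-(6,6'-dimethoxybiphenyl-3,3'-diyl)bis[1-(2,4,6-trihydroxyphenyl)ethan-1-one] | COc1ccc(CC(=O)c2c(O)cc(O)cc2O)cc1-c1cc(CC(=O)c2c(O)cc(O)cc2O)ccc1OC | intermediate
12 | 3,3'-(6,6'-dimethoxybiphenyl-3,3'-diyl)bis(5,7-dihydroxy-4H-chromen-4-one) | O=c1c(-c2ccc(OC)c(-c3cc(-c4coc5cc(O)cc(O)c5c4=O)ccc3OC)c2)coc2cc(O)cc(O)c12 | intermediate
13 | 3,3'-(6,6'-dimethoxybiphenyl-3,3'-diyl)bis(5,7-dimethoxy-4H-chromen-4-one) | O=c1c(-c2ccc(OC)c(-c3cc(-c4coc5cc(OC)cc(OC)c5c4=O)ccc3OC)c2)coc2cc(OC)cc(OC)c12 | intermediate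
14 | 8-chloro-3-[3'-(5,7-dimethoxy-4-oxo-4H-chromen-3-yl)-6,6'-dimethoxybiphenyl-3-yl]-5,7-dimethoxy-4H-chromen-4-one | O=c1c(-c2ccc(OC)c(-c3cc(-c4coc5c(Cl)c(OC)cc(OC)c5c4=O)ccc3OC)c2)coc2cc(OC)cc(OC)c12 | intermediate
15 | bisoflavolin N | O=c1c(-c2ccc(O)c(-c3cc(-c4coc5c(Cl)c(O)cc(O)c5c4=O)ccc3O)c2)coc2cc(O)cc(O)c12 | target

## Step count and least certain steps

Total step count: 12. Longest linear sequence: 11 steps (from 1 through steps 1–4 and 6–12); step 5 is a one-step side branch from 6.

**Step 8 (key step).** The most likely failure is folding in the wrong mode. Aldol closure of C2 onto C7 in one or both chains gives resorcylate-type rings, and if the two chains fold differently, mixed products follow. Methoxide can also cleave the triketone by retro-Claisen before it closes. The cause is that several enolate/carbonyl pairs lie six atoms apart, and only magnesium chelation separates them.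
Fallback: it sets out from 5 and rejoins the route at 13. 2,4,6-Trimethoxyphenyllithium (from 1,3,5-trimethoxybenzene and n-BuLi in THF) is added to both amide groups of 5 and gives 2,2'-(6,6'-dimethoxybiphenyl-3,3'-diyl)bis[1-(2,4,6-trimethoxyphenyl)ethan-1-one] F1. BCl3 in CH2Cl2 removes the one methyl group ortho to each ketone and gives 2,2'-(6,6'-dimethoxybiphenyl-3,3'-diyl)bis[1-(2-hydroxy-4,6-dimethoxyphenyl)ethan-1-one] F2. DMF, BF3·OEt2 and MsCl then close both pyranones and give 13 directly, which replaces steps 9 and 10. Ring A is then bought, not built.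

**Step 6.** The benzylic α-protons of the arylacetyl amide are acidic, so proton transfer to the strongly basic dianion may outrun acylation. This returns both partners after the quench and leaves mono-acylated material.
Fallback: it sets out from 4 and rejoins at 8, and replaces the hard enolate by soft enolisation. Saponification (LiOH, THF–H2O) gives 2,2'-(6,6'-dimethoxybiphenyl-3,3'-diyl)diacetic acid F3, and oxalyl chloride with catalytic DMF gives 2,2'-(6,6'-dimethoxybiphenyl-3,3'-diyl)diacetyl dichloride F4. In parallel, 6 is enolised with LiN(SiMe3)2 and acylated with allyl malonyl chloride to give allyl 4-(2,2-dimethyl-4-oxo-4H-1,3-dioxin-6-yl)-3-oxobutanoate F5. MgCl2 and pyridine in CH2Cl2 enolise F5, and F4 acylates it at the carbon between ketone and ester to give the diallyl bis(2-arylacetyl-3-oxobutanoate) F6. Pd(PPh3)4 and morpholine remove both allyl groups with decarboxylation and give 8.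

**Step 11.** The two chromones are remote and identical, so the reagent cannot distinguish a molecule that has already reacted. Under-chlorination and over-chlorination therefore occur together, and some attack at C6 may be added; the products differ little in polarity.
Fallback: it sets out from 1 and rejoins at 14. The halves are differentiated before they are joined, at the price of giving up the twofold fold. Friedel–Crafts acylation of phloroglucinol with 1 in BF3·OEt2 gives 2-(3-bromo-4-methoxyphenyl)-1-(2,4,6-trihydroxyphenyl)ethan-1-one F7. DMF and MsCl in the same flask convert it into 3-(3-bromo-4-methoxyphenyl)-5,7-dihydroxy-4H-chromen-4-one F8, and methylation (Me2SO4, K2CO3) gives 3-(3-bromo-4-methoxyphenyl)-5,7-dimethoxy-4H-chromen-4-one F9. One portion of F9 is chlorinated with N-chlorosuccinimide to 3-(3-bromo-4-methoxyphenyl)-8-chloro-5,7-dimethoxy-4H-chromen-4-one F10; a second chlorination of the same ring is slow, and a C6 isomer can be removed at this small stage. The other portion is borylated (B2pin2, PdCl2(dppf), KOAc) to 5,7-dimethoxy-3-[4-methoxy-3-(4,4,5,5-tetramethyl-1,3,2-dioxaborolan-2-yl)phenyl]-4H-chromen-4-one F11. Suzuki–Miyaura coupling of F10 with F11 (Pd(PPh3)4, K2CO3) joins the rings B through the C–Br bond and gives 14; the hindered, electron-rich C8–Cl bond stays intact.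

**Step 12.** Cleavage may stop at partly methylated stages. The 7-methoxy groups sit on an electron-poor ring, are not chelation-assisted and coordinate boron poorly; forcing the reaction risks decomposition of the polyphenol.
Fallback: it sets out from 12 and rejoins at 15, and changes the protecting groups on ring A. Benzylation (BnBr, K2CO3, DMF, 70 °C) gives 3,3'-(6,6'-dimethoxybiphenyl-3,3'-diyl)bis[5,7-bis(benzyloxy)-4H-chromen-4-one] F12. N-Chlorosuccinimide, as in step 11, gives the mono-8-chloride F13. BBr3 at −78 → 0 °C then cleaves the four benzyl ethers and the two electron-rich ring B methyl ethers, and gives 15 without a resistant 7-methyl ether to remove.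

## Further compounds

F1 | step 8 | 2,2'-(6,6'-dimethoxybiphenyl-3,3'-diyl)bis[1-(2,4,6-trimethoxyphenyl)ethan-1-one] | COc1ccc(CC(=O)c2c(OC)cc(OC)cc2OC)cc1-c1cc(CC(=O)c2c(OC)cc(OC)cc2OC)ccc1OC
F2 | step 8 | 2,2'-(6,6'-dimethoxybiphenyl-3,3'-diyl)bis[1-(2-hydroxy-4,6-dimethoxyphenyl)ethan-1-one] | COc1ccc(CC(=O)c2c(O)cc(OC)cc2OC)cc1-c1cc(CC(=O)c2c(O)cc(OC)cc2OC)ccc1OC
F3 | step 6 | 2,2'-(6,6'-dimethoxybiphenyl-3,3'-diyl)diacetic acid | COc1ccc(CC(=O)O)cc1-c1cc(CC(=O)O)ccc1OC
F4 | step 6 | 2,2'-(6,6'-dimethoxybiphenyl-3,3'-diyl)diacetyl dichloride | COc1ccc(CC(=O)Cl)cc1-c1cc(CC(=O)Cl)ccc1OC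
F5 | step 6 | allyl 4-(2,2-dimethyl-4-oxo-4H-1,3-dioxin-6-yl)-3-oxobutanoate | C=CCOC(=O)CC(=O)CC1=CC(=O)OC(C)(C)O1
F6 | step 6 | diallyl 2,2'-[(6,6'-dimethoxybiphenyl-3,3'-diyl)bis(1-oxoethane-2,1-diyl)]bis[4-(2,2-dimethyl-4-oxo-4H-1,3-dioxin-6-yl)-3-oxobutanoate] | COc1ccc(CC(=O)C(C(=O)OCC=C)C(=O)CC2=CC(=O)OC(C)(C)O2)cc1-c1cc(CC(=O)C(C(=O)OCC=C)C(=O)CC2=CC(=O)OC(C)(C)O2)ccc1OC
F7 | step 11 | 2-(3-bromo-4-methoxyphenyl)-1-(2,4,6-trihydroxyphenyl)ethan-1-one | COc1ccc(CC(=O)c2c(O)cc(O)cc2O)cc1Br
F8 | step 11 | 3-(3-bromo-4-methoxyphenyl)-5,7-dihydroxy-4H-chromen-4-one | COc1ccc(cc1Br)-c1coc2cc(O)cc(O)c2c1=O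
F9 | step 11 | 3-(3-bromo-4-methoxyphenyl)-5,7-dimethoxy-4H-chromen-4-one | COc1ccc(cc1Br)-c1coc2cc(OC)cc(OC)c2c1=O
F10 | step 11 | 3-(3-bromo-4-methoxyphenyl)-8-chloro-5,7-dimethoxy-4H-chromen-4-one | COc1ccc(cc1Br)-c1coc2c(Cl)c(OC)cc(OC)c2c1=O
F11 | step 11 | 5,7-dimethoxy-3-[4-methoxy-3-(4,4,5,5-tetramethyl-1,3,2-dioxaborolan-2-yl)phenyl]-4H-chromen-4-one | COc1ccc(cc1B1OC(C)(C)C(C)(C)O1)-c1coc2cc(OC)cc(OC)c2c1=O
F12 | step 12 | 3,3'-(6,6'-dimethoxybiphenyl-3,3'-diyl)bis[5,7-bis(benzyloxy)-4H-chromen-4-one] | O=c1c(-c2ccc(OC)c(-c3cc(-c4coc5cc(OCc6ccccc6)cc(OCc6ccccc6)c5c4=O)ccc3OC)c2)coc2cc(OCc3ccccc3)cc(OCc3ccccc3)c12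
F13 | step 12 | 5,7-bis(benzyloxy)-3-{3'-[5,7-bis(benzyloxy)-4-oxo-4H-chromen-3-yl]-6,6'-dimethoxybiphenyl-3-yl}-8-chloro-4H-chromen-4-one | O=c1c(-c2ccc(OC)c(-c3cc(-c4coc5c(Cl)c(OCc6ccccc6)cc(OCc6ccccc6)c5c4=O)ccc3OC)c2)coc2cc(OCc3ccccc3)cc(OCc3ccccc3)c12
A1 | alternative 1 | hexamethyl ether of the target, identical with 14 | O=c1c(-c2ccc(OC)c(-c3cc(-c4coc5c(Cl)c(OC)cc(OC)c5c4=O)ccc3OC)c2)coc2cc(OC)cc(OC)c12
A2 | alternative 1 | bis-flavanone, 8-chloro-2-[3'-(5,7-dimethoxy-4-oxochroman-2-yl)-6,6'-dimethoxybiphenyl-3-yl]-5,7-dimethoxychroman-4-one (mixture of stereoisomers at both C2) | COc1ccc(C2CC(=O)c3c(OC)cc(OC)cc3O2)cc1-c1cc(C2CC(=O)c3c(OC)cc(OC)c(Cl)c3O2)ccc1OC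
A3 | alternative 2 | methyl 2-[3-(5-bromo-2-methoxyphenyl)-4-oxocyclohex-2-en-1-yl]acetate (racemic) | COC(=O)CC1CCC(=O)C(c2cc(Br)ccc2OC)=C1
A4 | alternative 3 | bis(2-aryl-3-hydroxypropenone), enol form of the bis(α-formyl deoxybenzoin) | O=C(c1c(OCc2ccccc2)cc(OC)cc1OC)/C(=C\O)c1ccc(OC)c(-c2cc(/C(=C/O)C(=O)c3c(OCc4ccccc4)c(Cl)c(OC)cc3OC)ccc2OC)c1
A5 | alternative 3 | bis(chalcone epoxide), each epoxide trans and racemic, one diastereomer drawn | O=C(c1c(OCc2ccccc2)cc(OC)cc1OC)[C@@H]1O[C@H]1c1ccc(OC)c(-c2cc([C@H]3O[C@@H]3C(=O)c3c(OCc4ccccc4)c(Cl)c(OC)cc3OC)ccc2OC)c1
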